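**Retrosynthetic overview**
- Ring A is bought as methyl β-orcinolcarboxylate; only ring B is built, and the last disconnection is hydrogenolysis of the benzyl ethers at ring B O3 and O4.
- The strategy rests on the three contiguous oxygens of ring B: C2–OH, C3–O and C4–O map onto the carbonyl carbon and the two alkoxy carbons of a squarate-derived cyclobutenone, and C5–H onto its fourth carbon. C6 (methyl) and C1 (ester carbon) map onto the β- and α-carbons of a crotonate that already carries ring A as its aryl ester.
- Ring B is cut at C5–C6 (Stille coupling of a 4-chlorocyclobutenone with a β-stannyl enoate) and at C1–C2 (ring opening to a dienylketene, then 6π electrocyclisation).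
- The chloride comes from squaric acid by benzyl esterification, mono-reduction and chlorination. The stannane comes from ethyl but-2-ynoate by stannylcupration, saponification and O4-selective esterification of the ring A phenol.

Key step: step 7

Remark on the chemistry: alcohol 4, chloride 5 and dienone 14 are racemic. Their single stereocenter is erased when ring B becomes aromatic, and the target has no stereocenter.

**Step 1**
Reactants: 1 squaric acid; 2 benzyl alcohol
Product: 3 dibenzyl squarate (3,4-bis(benzyloxy)cyclobut-3-ene-1,2-dione)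
Conditions: BnOH (2.5 equiv), toluene, reflux, Dean–Stark
Reagents that add atoms: benzyl alcohol (second equivalent), OCc1ccccc1
Why: Squaric acid is a strong vinylogous acid that undergoes self-catalysed Fischer-type esterification at both hydroxyls with two equivalents of a primary alcohol once water is removed azeotropically, as in the standard preparation of dialkyl squarates.

**Step 2**
Reactants: 3 dibenzyl squarate
Product: 4 2,3-bis(benzyloxy)-4-hydroxycyclobut-2-en-1-one (racemic)
Conditions: LiAlH(OtBu)3 (1.05 equiv), THF, −78 to −20 °C; then H2O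
Reagents that add atoms: none
Why: Chemoselective 1,2-reduction, in which the single hydride of the bulky aluminate adds to one of the two equivalent carbonyls and the resulting alkoxide blocks a second reduction; the new C4 stereocenter forms as a racemate and is destroyed later.

**Step 3**
Reactants: 4 2,3-bis(benzyloxy)-4-hydroxycyclobut-2-en-1-one
Product: 5 2,3-bis(benzyloxy)-4-chlorocyclobut-2-en-1-one (racemic)
Conditions: PPh3, (Cl3C)2CO, CH2Cl2, −40 to 0 °C
Reagents that add atoms: hexachloroacetone, O=C(C(Cl)(Cl)Cl)C(Cl)(Cl)Cl
Why: Appel-type chlorination under neutral conditions, in which the hydroxyl is activated on phosphorus and chloride substitutes at C4 (allylic and alpha to the ketone), while any chloride that adds at C2 gives an α-chloro ether that should re-ionise and funnel to the conjugated chloride 5.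

**Step 4**
Reactants: 6 ethyl but-2-ynoate
Product: 8 ethyl (E)-3-(tributylstannyl)but-2-enoate, via alkenylcopper adduct 7 (not isolated)
Conditions: Bu3SnH, LiN(iPr)2, THF, 0 °C; CuBr·SMe2, −78 °C; then 6, MeOH, −78 °C
Reagents that add atoms: tributyltin hydride, CCCC[SnH](CCCC)CCCC
Why: Stannylcupration of an ynoate, in which Bu3SnCu adds syn with tin at the β-carbon and the methanol present protonates adduct 7 with retention before it can equilibrate through the allenoate, which fixes the E geometry (tin trans to the ester).

**Step 5**
Reactants: 8 ethyl (E)-3-(tributylstannyl)but-2-enoate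
Product: 9 (E)-3-(tributylstannyl)but-2-enoic acid
Conditions: LiOH·H2O, THF/MeOH/H2O, rt; work-up with cold 1 M HCl to pH 4
Reagents that add atoms: lithium hydroxide, [Li+].[OH-]
Why: Saponification of an unhindered ethyl ester; the alkenyl–tin bond is stable to hydroxide and, being deactivated toward protonation by the conjugated carboxyl group, should tolerate brief cold acidification.

**Step 6**
Reactants: 9 (E)-3-(tributylstannyl)but-2-enoic acid; 10 methyl 2,4-dihydroxy-3,6-dimethylbenzoate
Product: 11 3-hydroxy-4-(methoxycarbonyl)-2,5-dimethylphenyl (E)-3-(tributylstannyl)but-2-enoate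
Conditions: DCC, DMAP (10 mol %), CH2Cl2, 0 °C to rt
Reagents that add atoms: none
Why: Steglich esterification, expected at O4 because the 2-hydroxyl of 10 is hydrogen-bonded to the ortho ester carbonyl and flanked by two substituents, as in classical depside syntheses with this phenol.

**Step 7**
Reactants: 5 2,3-bis(benzyloxy)-4-chlorocyclobut-2-en-1-one; 11 3-hydroxy-4-(methoxycarbonyl)-2,5-dimethylphenyl (E)-3-(tributylstannyl)but-2-enoate
Product: 15 methyl 4-{[3,4-bis(benzyloxy)-2-hydroxy-6-methylbenzoyl]oxy}-2-hydroxy-3,6-dimethylbenzoate, via alkenylcyclobutenone 12 (not isolated), via dienylketene 13 (not isolated), via cyclohexadienone 14 (not isolated)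
Conditions: Pd2(dba)3 (2.5 mol %), tri(2-furyl)phosphine (10 mol %), dioxane, 50 °C; then 100 °C
Reagents that add atoms: none
Why: Zerovalent palladium ionises the C4–Cl bond of 5 to an η3-oxocyclobutenylpalladium chloride, the alkenyl group of 11 is transferred from tin with retention of the E geometry, and reductive elimination at C4 gives 12 (Stille coupling, forming ring B C5–C6). On warming, 12 undergoes reversible conrotatory 4π ring opening to dienylketene 13, which closes ring B by a thermal disrotatory 6π electrocyclisation joining the ketene carbon to the enoate α-carbon (ring B C1–C2), and enolisation of 14 gives the phenol. The closest known reaction type is the palladium-catalysed cross-coupling of 4-chlorocyclobutenones with alkenylstannanes followed by thermal ring expansion to phenols. No stereocenter survives, since the C4 center of 5 and the transient center of 14 are both erased on aromatisation. The step needs coupling at the CH terminus C4 and not at the benzyloxy-bearing terminus C2 of the allyl unit, which the lower substitution at C4 and the retained vinylogous ester conjugation favour, and it needs the alkenyl group to rotate inward, which the reversible ring opening supplies because only that ketene can cyclise. The position of tin on the β-carbon fixes the substitution pattern of ring B, and the E geometry keeps the aryl ester on the outside of the closing triene.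

**Step 8**
Reactants: 15 methyl 4-{[3,4-bis(benzyloxy)-2-hydroxy-6-methylbenzoyl]oxy}-2-hydroxy-3,6-dimethylbenzoate
Product: 16 methyl 2-hydroxy-3,6-dimethyl-4-[(2,3,4-trihydroxy-6-methylbenzoyl)oxy]benzoate (target)
Conditions: H2 (1 atm), 10% Pd/C, EtOAc, rt
Reagents that add atoms: none
Why: Hydrogenolysis of benzyl aryl ethers over palladium on carbon under neutral conditions, which leaves the aryl ester, the methyl ester and both arenes untouched and releases the oxygen-sensitive pyrogallol unit without base or oxidant.

**Compound list**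
1 | squaric acid (3,4-dihydroxycyclobut-3-ene-1,2-dione) | OC1=C(O)C(=O)C1=O | starting material
2 | benzyl alcohol | OCc1ccccc1 | starting material
3 | dibenzyl squarate (3,4-bis(benzyloxy)cyclobut-3-ene-1,2-dione) | O=C1C(=O)C(OCc2ccccc2)=C1OCc1ccccc1 | intermediate
4 | 2,3-bis(benzyloxy)-4-hydroxycyclobut-2-en-1-one (racemic) | O=C1C(O)C(OCc2ccccc2)=C1OCc1ccccc1 | intermediate
5 | 2,3-bis(benzyloxy)-4-chlorocyclobut-2-en-1-one (racemic) | O=C1C(Cl)C(OCc2ccccc2)=C1OCc1ccccc1 | intermediate
6 | ethyl but-2-ynoate | CCOC(=O)C#CC | starting material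
7 | ethyl (Z)-2-cuprio-3-(tributylstannyl)but-2-enoate (alkenylcopper adduct, ligands omitted) | CCOC(=O)/C([Cu])=C(\C)[Sn](CCCC)(CCCC)CCCC | intermediate (not isolated)
8 | ethyl (E)-3-(tributylstannyl)but-2-enoate | CCOC(=O)/C=C(\C)[Sn](CCCC)(CCCC)CCCC | intermediate
9 | (E)-3-(tributylstannyl)but-2-enoic acid | OC(=O)/C=C(\C)[Sn](CCCC)(CCCC)CCCC | intermediate
10 | methyl 2,4-dihydroxy-3,6-dimethylbenzoate | COC(=O)c1c(C)cc(O)c(C)c1O | starting material
11 | 3-hydroxy-4-(methoxycarbonyl)-2,5-dimethylphenyl (E)-3-(tributylstannyl)but-2-enoate | COC(=O)c1c(C)cc(OC(=O)/C=C(\C)[Sn](CCCC)(CCCC)CCCC)c(C)c1O | intermediate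
12 | 3-hydroxy-4-(methoxycarbonyl)-2,5-dimethylphenyl (E)-3-[2,3-bis(benzyloxy)-4-oxocyclobut-2-en-1-yl]but-2-enoate (racemic) | COC(=O)c1c(C)cc(OC(=O)/C=C(\C)C2C(=O)C(OCc3ccccc3)=C2OCc2ccccc2)c(C)c1O | intermediate (not isolated)
13 | 3-hydroxy-4-(methoxycarbonyl)-2,5-dimethylphenyl (2E,4E)-5,6-bis(benzyloxy)-3-methyl-7-oxohepta-2,4,6-trienoate (C3 and the ketene-bearing C6 cis across C4=C5) | COC(=O)c1c(C)cc(OC(=O)/C=C(C)/C=C(OCc2ccccc2)\C(OCc2ccccc2)=C=O)c(C)c1O | intermediate (not isolated)
14 | 3-hydroxy-4-(methoxycarbonyl)-2,5-dimethylphenyl 3,4-bis(benzyloxy)-6-methyl-2-oxocyclohexa-3,5-diene-1-carboxylate (racemic) | COC(=O)c1c(C)cc(OC(=O)C2C(C)=CC(OCc3ccccc3)=C(OCc3ccccc3)C2=O)c(C)c1O | intermediate (not isolated)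
15 | methyl 4-{[3,4-bis(benzyloxy)-2-hydroxy-6-methylbenzoyl]oxy}-2-hydroxy-3,6-dimethylbenzoate | COC(=O)c1c(C)cc(OC(=O)c2c(C)cc(OCc3ccccc3)c(OCc3ccccc3)c2O)c(C)c1O | intermediate
16 | methyl 2-hydroxy-3,6-dimethyl-4-[(2,3,4-trihydroxy-6-methylbenzoyl)oxy]benzoate | COC(=O)c1c(C)cc(OC(=O)c2c(C)cc(O)c(O)c2O)c(C)c1O | target

**Totals**
Total step count: 8.
Longest linear sequence: 5 steps (steps 1, 2, 3, 7, 8 or steps 4, 5, 6, 7, 8).

**Steps most likely to fail**

Step 7. Transmetalation of the electron-poor, β,β-disubstituted stannane may be slow. The oxocyclobutenylpalladium intermediate could then decay by loss of a benzyl group. During the heating, the free ring A phenol could add to the dienylketene, or the aryl enoate could transfer its acyl group. The fallback separates the ring construction from the depside bond and sets out from acid 9. Steglich esterification of 9 with 2-(trimethylsilyl)ethanol should give 2-(trimethylsilyl)ethyl (E)-3-(tributylstannyl)but-2-enoate F1, a partner without phenol or aryl ester that tolerates longer heating. Coupling of F1 with chloride 5 under the Pd2(dba)3 and tri(2-furyl)phosphine conditions should give 2-(trimethylsilyl)ethyl (E)-3-[2,3-bis(benzyloxy)-4-oxocyclobut-2-en-1-yl]but-2-enoate F2. This should open to the dienylketene 2-(trimethylsilyl)ethyl (2E,4E)-5,6-bis(benzyloxy)-3-methyl-7-oxohepta-2,4,6-trienoate F3 and close to 2-(trimethylsilyl)ethyl 3,4-bis(benzyloxy)-6-methyl-2-oxocyclohexa-3,5-diene-1-carboxylate F4. Enolisation then gives 2-(trimethylsilyl)ethyl 3,4-bis(benzyloxy)-2-hydroxy-6-methylbenzoate F5. Bu4NF in THF should release 3,4-bis(benzyloxy)-2-hydroxy-6-methylbenzoic acid F6. Condensation of F6 with phenol 10 at O4 (trifluoroacetic anhydride, toluene, rt, the classical depside condensation) comes back to the route at 15.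

Step 3. The C4 leaving group may ionise with help from the C2 benzyloxy group. The cation can then lose a benzyl group to chloride (collapse to benzyl semisquarate) or recombine at C2, during the chlorination, on silica or on storage. The fallback replaces the isolated chloride by an allylic acetate and sets out from alcohol 4. Ac2O, pyridine and catalytic DMAP at 0 °C should give 2,3-bis(benzyloxy)-4-oxocyclobut-2-en-1-yl acetate F7 under basic, non-ionising conditions. F7 is then coupled with stannane 11 under conditions known for allylic acetates and organostannanes (Pd2(dba)3, tri(2-furyl)phosphine, LiCl, DMF, 50 °C then 100 °C). Zerovalent palladium should generate the same oxocyclobutenylpalladium chloride in the flask, and the sequence passes through 12, 13 and 14 and comes back to the route at 15.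

Step 6. Carboxyl activation of the stannyl acid may be diverted to the N-acylurea. The acylpyridinium ion can also lose the E geometry or the tin through its dienolate, and over-acylation at O2 would consume material. The fallback forms the aryl ester before tin is introduced and sets out from phenol 10. DCC/DMAP esterification of 10 with commercial but-2-ynoic acid at O4 should give methyl 4-(but-2-ynoyloxy)-2-hydroxy-3,6-dimethylbenzoate F8. Stannylcupration of F8 with Bu3SnCu·SMe2 in THF at −78 °C, with methanol present, should place tin at the β-carbon by syn addition. It passes through the alkenylcopper adduct 3-hydroxy-4-(methoxycarbonyl)-2,5-dimethylphenyl (Z)-2-cuprio-3-(tributylstannyl)but-2-enoate F9, whose protonation comes back to the route at 11.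

**Further compounds**
F1 | step 7 | 2-(trimethylsilyl)ethyl (E)-3-(tributylstannyl)but-2-enoate | C[Si](C)(C)CCOC(=O)/C=C(\C)[Sn](CCCC)(CCCC)CCCC
F2 | step 7 | 2-(trimethylsilyl)ethyl (E)-3-[2,3-bis(benzyloxy)-4-oxocyclobut-2-en-1-yl]but-2-enoate | C[Si](C)(C)CCOC(=O)/C=C(\C)C1C(=O)C(OCc2ccccc2)=C1OCc1ccccc1
F3 | step 7 | 2-(trimethylsilyl)ethyl (2E,4E)-5,6-bis(benzyloxy)-3-methyl-7-oxohepta-2,4,6-trienoate | C[Si](C)(C)CCOC(=O)/C=C(C)/C=C(OCc1ccccc1)\C(OCc1ccccc1)=C=O
F4 | step 7 | 2-(trimethylsilyl)ethyl 3,4-bis(benzyloxy)-6-methyl-2-oxocyclohexa-3,5-diene-1-carboxylate | C[Si](C)(C)CCOC(=O)C1C(C)=CC(OCc2ccccc2)=C(OCc2ccccc2)C1=O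
F5 | step 7 | 2-(trimethylsilyl)ethyl 3,4-bis(benzyloxy)-2-hydroxy-6-methylbenzoate | C[Si](C)(C)CCOC(=O)c1c(C)cc(OCc2ccccc2)c(OCc2ccccc2)c1O
F6 | step 7 | 3,4-bis(benzyloxy)-2-hydroxy-6-methylbenzoic acid | OC(=O)c1c(C)cc(OCc2ccccc2)c(OCc2ccccc2)c1O
F7 | step 3 | 2,3-bis(benzyloxy)-4-oxocyclobut-2-en-1-yl acetate | CC(=O)OC1C(=O)C(OCc2ccccc2)=C1OCc1ccccc1
F8 | step 6 | methyl 4-(but-2-ynoyloxy)-2-hydroxy-3,6-dimethylbenzoate | COC(=O)c1c(C)cc(OC(=O)C#CC)c(C)c1O
F9 | step 6 | 3-hydroxy-4-(methoxycarbonyl)-2,5-dimethylphenyl (Z)-2-cuprio-3-(tributylstannyl)but-2-enoate | COC(=O)c1c(C)cc(OC(=O)/C([Cu])=C(\C)[Sn](CCCC)(CCCC)CCCC)c(C)c1O
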